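The seven-membered carbocycle (angelate carbinol C1, methylene C2, tiglate carbinol C3, CMe2 C4, cyclobutane carbons C5, C10 and methyl-bearing C11) is opened at C1–C2. It is closed last by a Dieckmann condensation: the C2 ester enolate of a two-carbon arm on C4 attacks an ester on C11. Because C11 is quaternary, only this direction is possible, and both arms sit on the cyclobutane face opposite the enone bridge. One operation forms the ring and a β-keto ester that programmes the C2=C3 enone and hence both carbinols. The precursor is a verbenone-like bicyclo[3.1.1]heptenone diester made from (+)-2-carene.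

Key step: step 8

Atom labels used below (they only name positions): C1 carbinol carbon of the angelate, C2 ring CH2, C3 carbinol carbon of the tiglate, C4 CMe2, C5 cyclobutane CH bonded to C4, C6 cyclobutane CH next to the ketone, C7 ketone carbon, C8 vinylic CH, C9 vinylic C–CH3, C10 cyclobutane CH next to C9, C11 quaternary C–CH3; ring A is the cyclohexenone ring C5–C6–C7–C8–C9–C10.

Assumption: commercial (+)-2-carene is the (1S,6R) enantiomer, and the hand of the chiral diphosphine in step 10 is the one that places boron on the C10 side of C3 (to be confirmed by testing both hands).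

Step 1
Reactants: 1 (+)-2-carene
Product: 2 car-2-en-4-one
Conditions: CrO3, 3,5-dimethylpyrazole, CH2Cl2, −20 °C
Reagents that add atoms: chromium trioxide, O=[Cr](=O)=O
Why: Allylic oxidation with the CrO3–3,5-dimethylpyrazole complex should attack the only allylic methylene (the future C8) and give the enone without touching the two cyclopropane stereocentres.

Step 2
Reactants: 2 car-2-en-4-one
Product: 3 cis-car-2-en-4-ol
Conditions: NaBH4, CeCl3·7H2O, MeOH, −40 °C
Reagents that add atoms: none
Why: Luche 1,2-reduction; hydride should approach from the face remote from the gem-dimethylcyclopropane, so the new C8 hydroxyl (new stereocentre) ends up on the cyclopropane face.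

Step 3
Reactants: 3 cis-car-2-en-4-ol; 4 triethyl orthopropionate
Product: 6 ethyl 2-(car-3-en-2-yl)propanoate, via mixed ketene acetal 5 (not isolated)
Conditions: propanoic acid (cat.), xylene, 140 °C, removal of EtOH
Reagents that add atoms: none
Why: Johnson–Claisen rearrangement; the ketene acetal on the C8 oxygen rearranges suprafacially, so C11 is delivered to C10 on the cyclopropane face (chirality transfer sets C10) and the alkene moves to C8=C9, while the C11 methine forms as an epimer mixture that step 6 erases.

Step 4
Reactants: 6 ethyl 2-(car-3-en-2-yl)propanoate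
Product: 7 ethyl 2-(5-oxocar-3-en-2-yl)propanoate
Conditions: CrO3, 3,5-dimethylpyrazole, CH2Cl2, −20 °C
Reagents that add atoms: chromium trioxide, O=[Cr](=O)=O
Why: Allylic oxidation at C7, the only allylic methylene, should give the cyclopropyl enone; ester and cyclopropane are inert.

Step 5
Reactants: 7 ethyl 2-(5-oxocar-3-en-2-yl)propanoate
Product: 10 cis-isopropenyl cyclohexenone ester, via iodo silyl dienol ether 8 (not isolated), via trienyl silyl ether 9 (not isolated)
Conditions: TMSI (Me3SiI), CH2Cl2, −40 °C; DBU, 0 to 25 °C; then 1 M HCl, THF
Reagents that add atoms: none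
Why: Silyl iodide opening of the cyclopropyl ketone (homo-conjugate addition of iodide at tertiary C4, cleaving the C4–C6 bond that is aligned with the carbonyl π system), E2 loss of HI towards a methyl group while the ketone is masked as its silyl dienol ether, then hydrolysis to the enone; C5 and C10 are untouched.

Step 6
Reactants: 10 cis-isopropenyl cyclohexenone ester
Product: 12 bicyclo[3.1.1]heptenone ester, via dilithium bis-enolate 11 (not isolated)
Conditions: LDA (LiN(i-Pr)2, 2.2 equiv), THF, −78 °C; then I2 (1.05 equiv), −78 to 0 °C
Reagents that add atoms: none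
Why: Iodine-mediated intramolecular oxidative coupling of the ketone α′-enolate (C6) with the ester enolate (C11) should close the cyclobutane 4-exo; C6 is dictated by the cis C5/C10 substitution and C11 by sterics, the bulky lithium ester-enolate terminus taking the open position anti to the enone bridge and the methyl the syn position.

Step 7
Reactants: 12 bicyclo[3.1.1]heptenone ester; 13 allyl acrylate
Product: 14 bicyclic allyl ethyl diester
Conditions: Fe(acac)3 (30 mol%), PhSiH3, EtOH, 60 °C
Reagents that add atoms: none
Why: HAT-initiated reductive olefin coupling (Giese addition); iron hydride transfers H to the CH2 terminus of the isopropenyl group and the tertiary C4 radical adds to the acrylate, which creates the gem-dimethyl quaternary carbon, while the electron-poor ring A enone is not a hydrogen-atom acceptor here.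

Step 8
Reactants: 14 bicyclic allyl ethyl diester
Product: 15 tricyclic allyl β-keto ester
Conditions: NaH (2.5 equiv), allyl alcohol (3 equiv), toluene, 80 °C; then AcOH
Reagents that add atoms: none
Why: Sodium allyloxide reversibly forms the ester enolate at C2, the only enolisable position next to an ester because C11 carries no hydrogen, and this carbon adds to the C1 ester carbonyl held on the same face of the cyclobutane; loss of ethoxide and irreversible deprotonation of the β-keto ester drive the equilibrium (Dieckmann condensation, an intramolecular Claisen condensation). The seven-membered ring C1–C2–C3–C4–C5–C10–C11 is closed in a 7-exo-trig manner. No stereocentre of the target is created: C2 is enolised in the product and becomes sp2 in step 9, and C5, C6, C10 and C11 are untouched. The step needs regioselectivity, which the quaternary C11 secures, and chemoselectivity over the ring A enone, whose bridgehead α-carbon C6 cannot enolise and whose carbonyl lies on the opposite face of the cyclobutane. Ester exchange is harmless, because in the allyl alcohol/allyloxide medium all exchanged esters converge on the allyl β-keto ester.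

Step 9
Reactants: 15 tricyclic allyl β-keto ester
Product: 16 tricyclic dienone
Conditions: Pd(OAc)2 (5 mol%), dppe, MeCN, 80 °C
Reagents that add atoms: none
Why: Palladium-catalysed decarboxylation–dehydrogenation of an allyl β-keto ester; oxidative addition to the allyl ester, loss of CO2 and β-hydride elimination from the palladium enolate towards C3 (C11 has no hydrogen) should give the C2=C3 enone.

Step 10
Reactants: 16 tricyclic dienone
Product: 18 C3 β-hydroxy ketone, via β-boryl ketone 17 (not isolated)
Conditions: CuCl (5 mol%), (R)-1-[(S)-2-(diphenylphosphino)ferrocenyl]ethyldicyclohexylphosphine, NaOt-Bu (cat.), B2pin2, MeOH, THF, 25 °C; then H2O2, pH 7 buffer, 0 °C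
Reagents that add atoms: hydrogen peroxide, OO
Why: Copper-catalysed asymmetric conjugate borylation followed by oxidation with retention; the copper boryl complex adds to C3 of the less substituted seven-ring enone (the ring A enone is β,β-disubstituted), and the ligand, not the nearly mirror-symmetric substrate, selects the face and so sets C3.

Step 11
Reactants: 18 C3 β-hydroxy ketone; 19 tiglaldehyde
Product: 20 C1 hydroxy C3 tiglate
Conditions: SmI2 (30 mol%), THF, −10 °C
Reagents that add atoms: none
Why: Evans–Tishchenko reduction; the C3 hydroxyl forms a samarium-bound hemiacetal with tiglaldehyde and delivers its hydride intramolecularly to the C1 ketone, which should give the 1,3-anti C1 alcohol (sets C1) and leave the tiglate on the C3 oxygen.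

Step 12
Reactants: 20 C1 hydroxy C3 tiglate; 21 angelic acid
Product: 22 target diester
Conditions: 2,4,6-trichlorobenzoyl chloride, Et3N, toluene, 25 °C; then 20, 80 °C
Reagents that add atoms: none
Why: Yamaguchi esterification through the mixed anhydride of angelic acid, run without a nucleophilic amine catalyst so that the (Z)-alkene should not isomerise to the tiglate; no stereocentre is affected.

Compound list
1 | (+)-2-carene, (1S,6R)-3,7,7-trimethylbicyclo[4.1.0]hept-2-ene | CC1(C)[C@@H]2[C@H]1CCC(C)=C2 | starting material
2 | car-2-en-4-one, (1S,6R)-3,7,7-trimethylbicyclo[4.1.0]hept-2-en-4-one | CC1(C)[C@@H]2[C@H]1CC(=O)C(C)=C2 | intermediate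
3 | cis-car-2-en-4-ol, (1S,4S,6R), hydroxyl on the cyclopropane face | CC1(C)[C@@H]2[C@H]1C[C@H](O)C(C)=C2 | intermediate
4 | triethyl orthopropionate | CCC(OCC)(OCC)OCC | starting material
5 | mixed ketene acetal, 1-ethoxyprop-1-enyl ether of 3 (not isolated) | CC1(C)[C@@H]2[C@H]1C[C@H](OC(OCC)=CC)C(C)=C2 | intermediate
6 | ethyl 2-(car-3-en-2-yl)propanoate, side chain at C10 on the cyclopropane face, both epimers at C11 | CC1(C)[C@@H]2[C@H]1CC=C(C)[C@@H]2C(C)C(=O)OCC | intermediate
7 | ethyl 2-(5-oxocar-3-en-2-yl)propanoate, cyclopropyl enone, both epimers at C11 | CC1(C)[C@@H]2[C@H]1C(=O)C=C(C)[C@@H]2C(C)C(=O)OCC | intermediate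
8 | iodo silyl dienol ether, C4 tertiary iodide, C6=C7 trimethylsilyl enol ether (not isolated) | CC(C)(I)[C@@H]1C=C(O[Si](C)(C)C)C=C(C)[C@@H]1C(C)C(=O)OCC | intermediate
9 | trienyl silyl ether, isopropenyl group on C5, C6=C7 trimethylsilyl enol ether (not isolated) | CC(=C)[C@@H]1C=C(O[Si](C)(C)C)C=C(C)[C@@H]1C(C)C(=O)OCC | intermediate
10 | ethyl 2-[2-methyl-4-oxo-6-(prop-1-en-2-yl)cyclohex-2-en-1-yl]propanoate, ring substituents at C10 and C5 cis, both epimers at C11 | CC(=C)[C@@H]1CC(=O)C=C(C)[C@@H]1C(C)C(=O)OCC | intermediate
11 | dilithium bis-enolate of 10, ketone enolate at C6 and ester enolate at C11 (not isolated) | [Li+].[Li+].CC(=C)[C@@H]1C=C([O-])C=C(C)[C@@H]1C(C)=C([O-])OCC | intermediate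
12 | ethyl 4,6-dimethyl-2-oxo-7-(prop-1-en-2-yl)bicyclo[3.1.1]hept-3-ene-6-carboxylate, ester and isopropenyl both anti to the enone bridge | CC(=C)[C@@H]2[C@H]3C(=O)C=C(C)[C@@H]2[C@@]3(C)C(=O)OCC | intermediate
13 | allyl acrylate | C=CC(=O)OCC=C | starting material
14 | allyl 4-[6-(ethoxycarbonyl)-4,6-dimethyl-2-oxobicyclo[3.1.1]hept-3-en-7-yl]-4-methylpentanoate, both arms anti to the enone bridge | C=CCOC(=O)CCC(C)(C)[C@@H]2[C@H]3C(=O)C=C(C)[C@@H]2[C@@]3(C)C(=O)OCC | intermediate
15 | tricyclic allyl β-keto ester, C1 ketone, allyl ester on C2 (epimers or enol), ring A enone | O=C1C(C(=O)OCC=C)CC(C)(C)[C@@H]2[C@H]3C(=O)C=C(C)[C@@H]2[C@]31C | intermediate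
16 | tricyclic dienone, 2,6,6,9-tetramethyltricyclo[5.4.0.0(2,8)]undeca-4,9-diene-3,11-dione (C1 ketone with C2=C3, C7 ketone with C8=C9) | O=C1C=CC(C)(C)[C@@H]2[C@H]3C(=O)C=C(C)[C@@H]2[C@]31C | intermediate
17 | β-boryl ketone, pinacolboryl group on C3 on the C10 side (not isolated) | O=C1C[C@@H](B4OC(C)(C)C(C)(C)O4)C(C)(C)[C@@H]2[C@H]3C(=O)C=C(C)[C@@H]2[C@]31C | intermediate
18 | C3 β-hydroxy ketone, hydroxyl on C3 on the C10 side, C1 ketone | O=C1C[C@@H](O)C(C)(C)[C@@H]2[C@H]3C(=O)C=C(C)[C@@H]2[C@]31C | intermediate
19 | tiglaldehyde, (E)-2-methylbut-2-enal | C/C=C(\C)C=O | starting material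
20 | C1 hydroxy C3 tiglate, C1 hydroxyl anti to the C3 tiglate | O[C@@H]1C[C@@H](OC(=O)/C(C)=C/C)C(C)(C)[C@@H]2[C@H]3C(=O)C=C(C)[C@@H]2[C@]31C | intermediate
21 | angelic acid, (Z)-2-methylbut-2-enoic acid | C/C=C(/C)C(=O)O | starting material
22 | target, C1 angelate C3 tiglate of the 2,6,6,9-tetramethyltricyclo[5.4.0.0(2,8)]undec-9-en-11-one diol | C/C=C(/C)C(=O)O[C@@H]1C[C@@H](OC(=O)/C(C)=C/C)C(C)(C)[C@@H]2[C@H]3C(=O)C=C(C)[C@@H]2[C@]31C | target

Total step count: 12. Longest linear sequence: 12 steps (the route is linear from 1).

Steps most likely to fail

Step 6. The bis-enolate may be iodinated without ring closure, may couple between molecules, or the tertiary iodo ester may lose HI. The enolate may also approach with its ester group on the side of the enone bridge, which would put C11 in the wrong configuration. The fallback sets out from 9, the trimethylsilyl dienol ether that step 5 passes through, isolated by omitting the acid work-up. LDA deprotonates only the ester, and CBr4 then gives the α-bromo ester silyl dienol ether F1. Irradiation with blue light and Ir(ppy)3 generates the tertiary α-ester radical, which adds to C6 of the electron-rich dienol ether. Oxidation of the α-siloxy radical by the oxidised photocatalyst and loss of the silyl group return the enone, and the route is rejoined at 12.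

Step 8. Attack on the neopentyl-type ester carbonyl on C11 may be too slow. Intermolecular condensation, enolate Claisen rearrangement of the allyl ester or slow degradation in the alkoxide medium could then take over. The fallback sets out from 12 and closes the ring by a radical C3–C4 bond formation instead:
- DIBAL-H (i-Bu2AlH) reduces ester and ketone to the bicyclic diol F2.
- Dess–Martin periodinane gives the keto aldehyde F3.
- Vinylmagnesium bromide (CH2=CHMgBr) at −78 °C adds to the aldehyde only and gives the allylic alcohol F4.
- A second Dess–Martin oxidation gives the vinyl ketone F5.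
- Fe(acac)3 and PhSiH3 close the seven-membered ring by HAT-initiated 7-endo Giese addition of the tertiary C4 radical to the vinyl ketone, giving the saturated tricyclic diketone F6.
- IBX dehydrogenation, possible only towards C2–C3, rejoins the route at 16.

Step 10. The two faces of the C2=C3 bond differ only through the remote enone bridge, so facial selectivity rests entirely on the catalyst and may be poor. The hindered C3, next to the quaternary C4, may react slowly enough for the ring A enone to compete. The fallback sets out from 16. Epoxidation of the seven-ring enone with H2O2 and the salt of a cinchona-derived primary amine (iminium activation, catalyst control) gives the epoxy ketone F7. SmI2 in THF/MeOH at −78 °C cleaves the C2–O bond and rejoins the route at 18.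

Further compounds
F1 | step 6 | α-bromo ester silyl dienol ether, bromine on C11 of compound 9 | CC(=C)[C@@H]1C=C(O[Si](C)(C)C)C=C(C)[C@@H]1C(C)(Br)C(=O)OCC
F2 | step 8 | bicyclic diol, CH2OH on C11 and hydroxyl at C7 (epimers) | CC(=C)[C@@H]2[C@H]3C(O)C=C(C)[C@@H]2[C@@]3(C)CO
F3 | step 8 | bicyclic keto aldehyde, formyl group on C11 | CC(=C)[C@@H]2[C@H]3C(=O)C=C(C)[C@@H]2[C@@]3(C)C=O
F4 | step 8 | allylic alcohol, 1-hydroxyprop-2-enyl group on C11 (epimers) | CC(=C)[C@@H]2[C@H]3C(=O)C=C(C)[C@@H]2[C@@]3(C)C(O)C=C
F5 | step 8 | vinyl ketone, acryloyl group on C11 | CC(=C)[C@@H]2[C@H]3C(=O)C=C(C)[C@@H]2[C@@]3(C)C(=O)C=C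
F6 | step 8 | saturated tricyclic diketone, C1 ketone with C2 and C3 methylenes | O=C1CCC(C)(C)[C@@H]2[C@H]3C(=O)C=C(C)[C@@H]2[C@]31C
F7 | step 10 | epoxy ketone, C2–C3 epoxide with oxygen on the C10 side | O=C1[C@H]4O[C@H]4C(C)(C)[C@@H]2[C@H]3C(=O)C=C(C)[C@@H]2[C@]31C
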